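**Retrosynthetic overview**
- The target comes from hispidulin by O-sulfation of the 7- and 4'-phenols; the 5-OH is hydrogen-bonded to the C4 carbonyl and stays free.
- Hispidulin comes from its 5,7,4'-tri-O-benzyl ether; the pyranone C ring, the only ring built, is closed by oxidative cyclisation of a 2'-hydroxychalcone.
- The key C–C bond (flavone C2–C3) is made by an intermolecular Claisen–Schmidt aldol condensation of a ring-A acetophenone with 4-(benzyloxy)benzaldehyde.
- The acetophenone comes from 3,5-bis(benzyloxy)-4-methoxyphenol by MOM-directed ortho-lithiation and acetylation, which fixes the 6-OMe unambiguously.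
- The phenol comes from methyl 3,5-dihydroxy-4-methoxybenzoate by benzylation, reduction/oxidation to the aldehyde and Baeyer–Villiger oxidation; rings A and B are purchased.

Assumption: the target has no stereocentre (it is achiral), so no enantiomer has to be selected; it is delivered as the free bis(hydrogen sulfate) drawn, and the racemic transient intermediates 12 and 14 lose their stereocentre within their own step.

**Route**

Step 1
Reactants: 1 methyl 3,5-dihydroxy-4-methoxybenzoate
Product: 2 methyl 3,5-bis(benzyloxy)-4-methoxybenzoate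
Conditions: BnBr (2.5 equiv), K2CO3, DMF, 60 °C
Reagents that add atoms: benzyl bromide, BrCc1ccccc1
Why: Williamson ether synthesis (SN2) on both phenoxides; the ester and the methyl ether are inert and no stereocentre is formed.

Step 2
Reactants: 2 methyl 3,5-bis(benzyloxy)-4-methoxybenzoate
Product: 3 [3,5-bis(benzyloxy)-4-methoxyphenyl]methanol
Conditions: LiAlH4, THF, 0 °C to rt; Fieser work-up (H2O, aq. NaOH)
Reagents that add atoms: none
Why: Hydride reduction of the ester to the primary benzylic alcohol; aryl benzyl and methyl ethers do not react.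

Step 3
Reactants: 3 [3,5-bis(benzyloxy)-4-methoxyphenyl]methanol
Product: 4 3,5-bis(benzyloxy)-4-methoxybenzaldehyde
Conditions: activated MnO2 (10 equiv), CH2Cl2, rt
Reagents that add atoms: none
Why: MnO2 oxidation is selective for benzylic alcohols and stops at the aldehyde.

Step 4
Reactants: 4 3,5-bis(benzyloxy)-4-methoxybenzaldehyde
Product: 6 3,5-bis(benzyloxy)-4-methoxyphenol, via aryl formate 5 (not isolated)
Conditions: mCPBA, CH2Cl2, 0 °C to rt; then K2CO3 (cat.), MeOH, rt
Reagents that add atoms: mCPBA (3-chloroperoxybenzoic acid), O=C(OO)c1cccc(Cl)c1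
Why: Baeyer–Villiger (Dakin-type) oxidation in which the electron-rich trialkoxyaryl group migrates to give the aryl formate, which is then methanolysed to the phenol.

Step 5
Reactants: 6 3,5-bis(benzyloxy)-4-methoxyphenol
Product: 7 1,3-bis(benzyloxy)-2-methoxy-5-(methoxymethoxy)benzene
Conditions: MOMCl, i-Pr2NEt, CH2Cl2, 0 °C to rt
Reagents that add atoms: chloromethyl methyl ether (MOMCl), COCCl
Why: O-alkylation of the phenol gives the MOM acetal, which serves as protecting group and as ortho-directing group for the next step.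

Step 6
Reactants: 7 1,3-bis(benzyloxy)-2-methoxy-5-(methoxymethoxy)benzene
Product: 9 1-[2,4-bis(benzyloxy)-3-methoxy-6-(methoxymethoxy)phenyl]ethan-1-one, via aryllithium 8 (not isolated)
Conditions: n-BuLi (1.1 equiv), THF, 0 °C, 1 h; then MeC(O)N(OMe)Me, −78 to 0 °C; aq. NH4Cl
Reagents that add atoms: N-methoxy-N-methylacetamide, CC(=O)N(C)OC
Why: Directed ortho-metalation at the C–H flanked by OMOM and OBn (the two free ring positions are equivalent), followed by Weinreb-amide acylation, whose chelated tetrahedral adduct prevents over-addition.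

Step 7
Reactants: 9 1-[2,4-bis(benzyloxy)-3-methoxy-6-(methoxymethoxy)phenyl]ethan-1-one
Product: 10 1-[2,4-bis(benzyloxy)-6-hydroxy-3-methoxyphenyl]ethan-1-one
Conditions: conc. HCl (cat.), MeOH–THF, 50 °C
Reagents that add atoms: none
Why: Acid-catalysed acetal methanolysis removes only the MOM group; benzyl and methyl ethers are stable and the chelated o-hydroxyacetophenone results.

Step 8
Reactants: 10 1-[2,4-bis(benzyloxy)-6-hydroxy-3-methoxyphenyl]ethan-1-one; 11 4-(benzyloxy)benzaldehyde
Product: 13 (2E)-1-[2,4-bis(benzyloxy)-6-hydroxy-3-methoxyphenyl]-3-[4-(benzyloxy)phenyl]prop-2-en-1-one, via aldol adduct 12 (not isolated)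
Conditions: KOH (50% aq.), EtOH–THF, rt, 48 h; then dil. HCl
Reagents that add atoms: none
Why: Claisen–Schmidt crossed aldol condensation of the ketone enolate with the non-enolisable aldehyde; E1cB dehydration erases the carbinol stereocentre and gives the thermodynamic (E)-enone.

Step 9
Reactants: 13 (2E)-1-[2,4-bis(benzyloxy)-6-hydroxy-3-methoxyphenyl]-3-[4-(benzyloxy)phenyl]prop-2-en-1-one
Product: 15 5,7-bis(benzyloxy)-2-[4-(benzyloxy)phenyl]-6-methoxy-4H-chromen-4-one, via flavanone 14 (not isolated)
Conditions: I2 (10 mol %), DMSO, 130 °C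
Reagents that add atoms: none
Why: I2/DMSO oxidative cyclisation: oxa-Michael closure to the racemic flavanone, then α-iodination and HI elimination with DMSO as terminal oxidant, which removes the C2 stereocentre.

Step 10
Reactants: 15 5,7-bis(benzyloxy)-2-[4-(benzyloxy)phenyl]-6-methoxy-4H-chromen-4-one
Product: 16 hispidulin (5,7-dihydroxy-2-(4-hydroxyphenyl)-6-methoxy-4H-chromen-4-one)
Conditions: H2 (1 atm), 10% Pd/C, THF–MeOH, rt
Reagents that add atoms: none
Why: Catalytic hydrogenolysis cleaves the three benzyl ethers, while the aryl methyl ether and the chromone C2=C3 bond survive at 1 atm and rt if the reaction is stopped at complete debenzylation.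

Step 11
Reactants: 16 hispidulin (5,7-dihydroxy-2-(4-hydroxyphenyl)-6-methoxy-4H-chromen-4-one)
Product: 18 hispidulin 7,4'-disulfate, via bis-pyridinium disulfate 17 (not isolated)
Conditions: SO3·pyridine (5 equiv), pyridine, rt; then Dowex 50W (H+), H2O, 0 °C, lyophilise
Reagents that add atoms: sulfur trioxide–pyridine complex, O=S(=O)([O-])[n+]1ccccc1
Why: O-sulfonation of the free 7- and 4'-phenols with an SO3–amine complex, while the 5-OH hydrogen-bonded to the C4 carbonyl is unreactive; cold cation exchange gives the free acid.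

**Compound list**
1 | methyl 3,5-dihydroxy-4-methoxybenzoate | COC(=O)c1cc(O)c(OC)c(O)c1 | starting material
2 | methyl 3,5-bis(benzyloxy)-4-methoxybenzoate | COC(=O)c1cc(OCc2ccccc2)c(OC)c(OCc2ccccc2)c1 | intermediate
3 | [3,5-bis(benzyloxy)-4-methoxyphenyl]methanol | OCc1cc(OCc2ccccc2)c(OC)c(OCc2ccccc2)c1 | intermediate
4 | 3,5-bis(benzyloxy)-4-methoxybenzaldehyde | O=Cc1cc(OCc2ccccc2)c(OC)c(OCc2ccccc2)c1 | intermediate
5 | 3,5-bis(benzyloxy)-4-methoxyphenyl formate (aryl formate) | O=COc1cc(OCc2ccccc2)c(OC)c(OCc2ccccc2)c1 | intermediate (not isolated)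
6 | 3,5-bis(benzyloxy)-4-methoxyphenol | Oc1cc(OCc2ccccc2)c(OC)c(OCc2ccccc2)c1 | intermediate
7 | 1,3-bis(benzyloxy)-2-methoxy-5-(methoxymethoxy)benzene | COCOc1cc(OCc2ccccc2)c(OC)c(OCc2ccccc2)c1 | intermediate
8 | [2,4-bis(benzyloxy)-3-methoxy-6-(methoxymethoxy)phenyl]lithium (aryllithium) | [Li]c1c(OCOC)cc(OCc2ccccc2)c(OC)c1OCc1ccccc1 | intermediate (not isolated)
9 | 1-[2,4-bis(benzyloxy)-3-methoxy-6-(methoxymethoxy)phenyl]ethan-1-one | CC(=O)c1c(OCOC)cc(OCc2ccccc2)c(OC)c1OCc1ccccc1 | intermediate
10 | 1-[2,4-bis(benzyloxy)-6-hydroxy-3-methoxyphenyl]ethan-1-one | CC(=O)c1c(O)cc(OCc2ccccc2)c(OC)c1OCc1ccccc1 | intermediate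
11 | 4-(benzyloxy)benzaldehyde | O=Cc1ccc(OCc2ccccc2)cc1 | starting material
12 | 1-[2,4-bis(benzyloxy)-6-hydroxy-3-methoxyphenyl]-3-[4-(benzyloxy)phenyl]-3-hydroxypropan-1-one (aldol adduct, racemic) | O=C(CC(O)c1ccc(OCc2ccccc2)cc1)c1c(O)cc(OCc2ccccc2)c(OC)c1OCc1ccccc1 | intermediate (not isolated)
13 | (2E)-1-[2,4-bis(benzyloxy)-6-hydroxy-3-methoxyphenyl]-3-[4-(benzyloxy)phenyl]prop-2-en-1-one | O=C(/C=C/c1ccc(OCc2ccccc2)cc1)c1c(O)cc(OCc2ccccc2)c(OC)c1OCc1ccccc1 | intermediate
14 | 5,7-bis(benzyloxy)-2-[4-(benzyloxy)phenyl]-6-methoxy-2,3-dihydro-4H-chromen-4-one (flavanone, racemic) | O=C1CC(c2ccc(OCc3ccccc3)cc2)Oc2cc(OCc3ccccc3)c(OC)c(OCc3ccccc3)c21 | intermediate (not isolated)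
15 | 5,7-bis(benzyloxy)-2-[4-(benzyloxy)phenyl]-6-methoxy-4H-chromen-4-one | O=c1cc(-c2ccc(OCc3ccccc3)cc2)oc2cc(OCc3ccccc3)c(OC)c(OCc3ccccc3)c12 | intermediate
16 | hispidulin (5,7-dihydroxy-2-(4-hydroxyphenyl)-6-methoxy-4H-chromen-4-one) | COc1c(O)cc2oc(-c3ccc(O)cc3)cc(=O)c2c1O | intermediate
17 | hispidulin 7,4'-disulfate bis-pyridinium salt | COc1c(OS(=O)(=O)[O-])cc2oc(-c3ccc(OS(=O)(=O)[O-])cc3)cc(=O)c2c1O.c1cc[nH+]cc1.c1cc[nH+]cc1 | intermediate (not isolated)
18 | hispidulin 7,4'-disulfate | COc1c(OS(=O)(=O)O)cc2oc(-c3ccc(OS(=O)(=O)O)cc3)cc(=O)c2c1O | target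

**Totals**
Total step count: 11. Longest linear sequence: 11 steps (1 to 18); aldehyde 11 is purchased.

**Three steps most likely to fail, with fallbacks**

Step 6 (ortho-lithiation and acetylation). The risks are competing benzylic deprotonation of the benzyl ethers and enolisation of the Weinreb amide by the hindered aryllithium. The fallback sets out from 7 and comes back at 9. Bromination of 7 with NBS in MeCN at 0 °C gives 1,3-bis(benzyloxy)-4-bromo-2-methoxy-5-(methoxymethoxy)benzene F1. Bromine–lithium exchange with n-BuLi in THF at −78 °C generates aryllithium 8 regiospecifically and too fast for benzylic metalation. Trapping with acetaldehyde gives racemic 1-[2,4-bis(benzyloxy)-3-methoxy-6-(methoxymethoxy)phenyl]ethan-1-ol F2, and Dess–Martin oxidation in CH2Cl2 with NaHCO3 delivers ketone 9.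

Step 9 (I2/DMSO oxidative cyclisation). The risks are a stall at the flavanone, ring iodination of the electron-rich A ring and HI-induced loss of the 5-O-benzyl group. The fallback sets out from 10 and comes back at 15, building the flavone oxidation level directly. The dianion of 10 (LiHMDS, 3.5 equiv, THF, −78 °C) is C-acylated with commercial 4-(benzyloxy)benzoyl chloride in an intermolecular Claisen-type condensation. This gives 1-[2,4-bis(benzyloxy)-6-hydroxy-3-methoxyphenyl]-3-[4-(benzyloxy)phenyl]propane-1,3-dione F3. Cyclodehydration of F3 with catalytic p-TsOH in toluene at 80 °C closes the pyranone ring to flavone 15.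

Step 11 (sulfation). The risks are mixtures of mono- and disulfate, difficult purification of the very polar product and hydrolysis of the free acid. The fallback sets out from 16 and comes back at 18, using a protected sulfate. Hispidulin 16 reacts with 2,2,2-trichloroethyl chlorosulfate (2.3 equiv), Et3N and DMAP in THF at 0 °C to rt to give hispidulin 7,4'-bis(2,2,2-trichloroethyl sulfate) F4, which can be purified on silica. Reductive removal of both trichloroethyl groups with Zn dust and ammonium formate in MeOH at rt, then the same cold H+ cation exchange, gives 18.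

**Further compounds**
F1 | step 6 | 1,3-bis(benzyloxy)-4-bromo-2-methoxy-5-(methoxymethoxy)benzene | COCOc1cc(OCc2ccccc2)c(OC)c(OCc2ccccc2)c1Br
F2 | step 6 | 1-[2,4-bis(benzyloxy)-3-methoxy-6-(methoxymethoxy)phenyl]ethan-1-ol (racemic) | CC(O)c1c(OCOC)cc(OCc2ccccc2)c(OC)c1OCc1ccccc1
F3 | step 9 | 1-[2,4-bis(benzyloxy)-6-hydroxy-3-methoxyphenyl]-3-[4-(benzyloxy)phenyl]propane-1,3-dione | O=C(CC(=O)c1ccc(OCc2ccccc2)cc1)c1c(O)cc(OCc2ccccc2)c(OC)c1OCc1ccccc1
F4 | step 11 | hispidulin 7,4'-bis(2,2,2-trichloroethyl sulfate) | COc1c(OS(=O)(=O)OCC(Cl)(Cl)Cl)cc2oc(-c3ccc(OS(=O)(=O)OCC(Cl)(Cl)Cl)cc3)cc(=O)c2c1O
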